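The constants were drawn at random within sensible limits; no experiment stands behind them.

Wednesday's, Sunday's and Friday's flasks receive the same amounts, 0.020 M of substrate and 0.0200 M of first nucleophile as undissolved solid, and they differ in temperature.

in all of them: substrate 0.020 M; second nucleophile 0.0120 M; solid first nucleophile 0.0200 M; capture agent 0.400 mM; time 4.0 h

| flask | remark | temperature |
|---|---|---|
| Wednesday's | at 50 °C until 80 min, from then on at 25 °C |  |
| Sunday's |  | 25 °C |
| Friday's |  | 50 °C |

    second nucleophile + open intermediate → other capture product (k1 = 0.20 L mol⁻¹ s⁻¹, Ea1 = 43.0 kJ mol⁻¹)
    substrate → open intermediate (k2 = 0.0034 s⁻¹, Ea2 = 88.0 kJ mol⁻¹)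
    open intermediate → solvolysis product (k3 = 0.0052 s⁻¹, Ea3 = 95.0 kJ mol⁻¹)
    first nucleophile + open intermediate → target (k4 = 0.14 L mol⁻¹ s⁻¹, Ea4 = 55.0 kJ mol⁻¹)
    solid first nucleophile ⇌ first nucleophile, rate k5*(cs5 - [first nucleophile]) while solid is left; crystals form when [first nucleophile] > cs5 (cs5 = 11 mM, k5 = 0.0063 s⁻¹)
    open intermediate + capture agent → trapped intermediate (k6 = 0.12 L mol⁻¹ s⁻¹, Ea6 = 64.0 kJ mol⁻¹)
    (constants at 25 °C)

- which flask leads in amount of target, in percent of the substrate charged ("all alike" within 1.5 percentage points) (Wednesday's / Sunday's / Friday's / all alike)
- how much target is there at the end, in percent of the substrate charged: Wednesday's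
- how much target is there at the end, in percent of the substrate charged: Sunday's
- how much target is there at the end, in percent of the substrate charged: Friday's

- solid, in amounts per volume of the solution: solid first nucleophile
- the constants hold at 25 °C; other temperatures follow from the activation energies
- at the start none of the solid first nucleophile is in solution

Two chemists argue over these flasks before anyone runs them. Both start from the selectivity of the open intermediate: the share taken by first nucleophile, which is that capture rate over L, the summed rate of its four exits per unit of open intermediate, with second nucleophile and capture agent held at their charges.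

Because the 0.0200 M charged is more than the 11 mM the solution holds, the first chemist takes first nucleophile at 11 mM throughout. That gives L = 0.00919 s⁻¹ and a share of 16.8% at 25 °C. With each constant raised by its activation energy, it gives L = 0.119 s⁻¹ and a share of 7.21% at 50 °C.

The second chemist counts turnovers instead. The substrate lives 294 s at 25 °C and 18.9 s at 50 °C. The dissolving carries no activation energy and takes 159 s at either temperature, so at 50 °C the substrate turns over sooner than first nucleophile arrives.

I side with the second chemist and make this a number. The undissolved gap shrinks as exp(−dt), where d is the dissolution coefficient. Averaged over the substrate's wait, with rate constant s, and then over the open intermediate's wait, the gap leaves s/(s+d) times L/(L+d). Subtracted from 1, this gives 0.792 in Sunday's flask and 0.151 in Friday's. Call it S, the fill seen, the mean fraction of saturation met by the open intermediate.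

Target is the share times S, so I reckon 13.3% for Sunday's flask and 1.09% for Friday's. Wednesday's cooling comes after 254 substrate lifetimes, so I reckon that flask as Friday's, 1.09%. My leader is Sunday's.

The forecast, close to mine but not the same, gave 1.2% for Wednesday's, 13.5% for Sunday's and 1.2% for Friday's, with Sunday's leading, the hot flasks finishing “before the slowly dissolving first nucleophile (its dissolution does not speed up with temperature) has built up”.

The simulation gives 1.14% for Wednesday's, 14.1% for Sunday's and 1.14% for Friday's, with Sunday's leading.

The first chemist's share stands above Friday's result by 6.1 percentage points and above Sunday's by 2.7 points. That view is right as S nears 1, and S is 0.792 in Sunday's flask against 0.151 in Friday's. For a repeat of Sunday's at 40 °C, L is 0.0427 s⁻¹, the share 10.4% and S 0.349, so I reckon target at 3.63%. That flask ends with 3.83% of target and 83.2% of solvolysis product.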